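**Retrosynthetic overview**

- Feature: seen from C4a, ring A has a local mirror plane through C4a and C7. C5 (OH) and C8a (O1) are the two oxygen-bearing carbons ortho to the acyl carbon, and C6, C7 and C8 all carry OMe. Both oxygens can therefore start as the two equivalent bromides of a 2,6-dibromo-3,4,5-trimethoxybenzoyl group.
- C5–OH is traced back to C5–Br (hydroxylation, last step). O1–C8a is cut to an enolate oxygen and an aryl C–Br bond, which leads to the dibromoaryl 1,3-diketone 6.
- C3–C4 is cut to acid chloride 3 and the lithium enolate of acetophenone 4; 3 comes from acid 1 by double bromination and chlorination.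
- Rings A and B are bought. Ring C (the pyranone) is the only ring formed, in step 4.

Key step: step 4

Remark: compound 6 is drawn as the diketo tautomer; it is expected to exist largely as the chelated enol, which does not change any step.

**Route**

Step 1
Reactants: 1 3,4,5-trimethoxybenzoic acid
Product: 2 2,6-dibromo-3,4,5-trimethoxybenzoic acid
Conditions: Br2 (2.2 equiv), AcOH, 20 to 50 °C
Reagents that add atoms: bromine, BrBr
Why: Electrophilic aromatic bromination should take C2 and then C6, each ortho to one methoxy group and para to another, while the protonated acid in AcOH and the small excess of bromine hold back ipso attack at C1 (bromodecarboxylation).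

Step 2
Reactants: 2 2,6-dibromo-3,4,5-trimethoxybenzoic acid
Product: 3 2,6-dibromo-3,4,5-trimethoxybenzoyl chloride
Conditions: (COCl)2 (1.5 equiv), DMF (cat.), CH2Cl2, 0 °C to rt; evaporation, used crude
Reagents that add atoms: oxalyl chloride, O=C(Cl)C(=O)Cl
Why: Acid chloride formation through the chloroiminium (Vilsmeier) species from DMF and oxalyl chloride is reliable for di-ortho-substituted benzoic acids and leaves aryl bromides and methyl ethers untouched.

Step 3
Reactants: 3 2,6-dibromo-3,4,5-trimethoxybenzoyl chloride; 4 1-(2,4,5-trimethoxyphenyl)ethan-1-one (2,4,5-trimethoxyacetophenone)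
Product: 6 1-(2,6-dibromo-3,4,5-trimethoxyphenyl)-3-(2,4,5-trimethoxyphenyl)propane-1,3-dione, via lithium 1-(2,4,5-trimethoxyphenyl)ethenolate 5 (not isolated)
Conditions: 4 (2.0 equiv), LiN(SiMe3)2 (2.1 equiv), THF, −78 °C; then 3 (1.0 equiv), −78 to 0 °C; aq. NH4Cl, 1 M HCl
Reagents that add atoms: none
Why: Claisen-type C-acylation of a preformed lithium enolate by an acid chloride should give the 1,3-diketone, the second equivalent of enolate deprotonating the more acidic product so that it is not acylated again, and the amide base does not exchange the aryl bromides.

Step 4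
Reactants: 6 1-(2,6-dibromo-3,4,5-trimethoxyphenyl)-3-(2,4,5-trimethoxyphenyl)propane-1,3-dione
Product: 7 5-bromo-6,7,8-trimethoxy-2-(2,4,5-trimethoxyphenyl)-4H-chromen-4-one
Conditions: CuI (10 mol%), 1,10-phenanthroline (20 mol%), K2CO3 (2.0 equiv), dry degassed DMF, 100 °C, N2
Reagents that add atoms: none
Why: K2CO3 forms the diketonate, which binds monovalent copper; rotation about C3–C4 places the oxygen on the ring B side next to one ortho C–Br bond, where oxidative addition to an aryl species of trivalent copper and C–O reductive elimination form O1–C8a, and an addition-elimination path through an anion stabilised by the C4 carbonyl would give the same product. The closest known reaction type is the intramolecular Ullmann-type O-arylation of 1-(2-haloaryl)-1,3-diketones to flavones, which is also known to run with base alone in DMF. Ring C closes as a six-membered ring by ipso substitution at an sp2 carbon, the breaking C–Br bond lying outside the new ring (6-exo with respect to the leaving group). No stereocentre is formed. Site selectivity is not needed because the two C–Br carbons are interchanged by rotation about the aryl–carbonyl bond, and O-arylation is secured because attack by C3 or by the C4 oxygen would close a four-membered ring. The bromide left at C5 has no internal nucleophile in reach and should survive for step 5.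

Step 5
Reactants: 7 5-bromo-6,7,8-trimethoxy-2-(2,4,5-trimethoxyphenyl)-4H-chromen-4-one
Product: 8 agehoustin E, 5-hydroxy-6,7,8-trimethoxy-2-(2,4,5-trimethoxyphenyl)-4H-chromen-4-one
Conditions: Cu(acac)2 (5 mol%), N,N'-bis(4-hydroxy-2,6-dimethylphenyl)oxalamide (5 mol%), LiOH·H2O (3 equiv), DMSO/H2O (4:1), 80 °C; then 1 M HCl
Reagents that add atoms: lithium hydroxide, [Li+].[OH-]
Why: Ullmann-type copper-catalysed hydroxylation of an aryl bromide should be helped by the C4 carbonyl next to C5, which withdraws electron density and can hold copper beside the C–Br bond (ortho effect), and any hydroxide-induced opening of ring C is harmless because the opened diketone has a symmetric 2,6-dihydroxyaryl ring and recloses to the same flavone on acidification.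

**Compound list**

1 | 3,4,5-trimethoxybenzoic acid | COc1cc(C(=O)O)cc(OC)c1OC | starting material
2 | 2,6-dibromo-3,4,5-trimethoxybenzoic acid | COc1c(OC)c(Br)c(C(=O)O)c(Br)c1OC | intermediate
3 | 2,6-dibromo-3,4,5-trimethoxybenzoyl chloride | COc1c(OC)c(Br)c(C(=O)Cl)c(Br)c1OC | intermediate
4 | 1-(2,4,5-trimethoxyphenyl)ethan-1-one | CC(=O)c1cc(OC)c(OC)cc1OC | starting material
5 | lithium 1-(2,4,5-trimethoxyphenyl)ethenolate | [Li+].C=C([O-])c1cc(OC)c(OC)cc1OC | intermediate (not isolated)
6 | 1-(2,6-dibromo-3,4,5-trimethoxyphenyl)-3-(2,4,5-trimethoxyphenyl)propane-1,3-dione | COc1cc(OC)c(C(=O)CC(=O)c2c(Br)c(OC)c(OC)c(OC)c2Br)cc1OC | intermediate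
7 | 5-bromo-6,7,8-trimethoxy-2-(2,4,5-trimethoxyphenyl)-4H-chromen-4-one | COc1cc(OC)c(-c2cc(=O)c3c(Br)c(OC)c(OC)c(OC)c3o2)cc1OC | intermediate
8 | agehoustin E | COc1cc(OC)c(-c2cc(=O)c3c(O)c(OC)c(OC)c(OC)c3o2)cc1OC | target

**Step count**

Total steps: 5. Longest linear sequence: 5 steps (1 to 8); ketone 4 enters in step 3.

**Steps most likely to fail**

Step 4. The ring closure may be slow because the C4 carbonyl has to turn into the plane of ring A against the second ortho bromine, so hydrodebromination and retro-Claisen cleavage of the diketone could take over. The fallback sets out from 6 and brings the oxygen in from outside before the ring is closed. Exhaustive copper-catalysed hydroxylation (Cu(acac)2, the oxalamide ligand of step 5, LiOH·H2O, DMSO/H2O, 100 °C) would replace both bromides and give 1-(2,6-dihydroxy-3,4,5-trimethoxyphenyl)-3-(2,4,5-trimethoxyphenyl)propane-1,3-dione F1. Acid cyclodehydration (cat. H2SO4, AcOH, 90 °C) would then close ring C at O1–C2. The two phenols of F1 are equivalent, so only one flavone can form, and any material that has already cyclised and been hydroxylated converges on the same product. The fallback comes back to the route at 8.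

Step 5. Hydrodebromination at the doubly ortho-substituted C5 and hydroxide attack at C2 with degradation of ring C may compete with C–O coupling. The fallback sets out from 7 and uses an Ullmann methoxylation (CuBr cat., NaOMe, MeOH/DMF, 110 °C) to give 5,6,7,8-tetramethoxy-2-(2,4,5-trimethoxyphenyl)-4H-chromen-4-one F2. Chelation-controlled cleavage of the methyl ether next to the C4 carbonyl (BCl3, about 1.2 equiv, CH2Cl2, −20 to 0 °C) should then free only the C5 hydroxyl. The fallback comes back to the route at 8.

Step 3. O-acylation of the enolate, or sluggish attack on the di-ortho-substituted acid chloride, may lower the supply of diketone. The fallback sets out from 3 and reverses the roles of the partners. Me2CuLi (Et2O, −78 °C) would convert 3 into 1-(2,6-dibromo-3,4,5-trimethoxyphenyl)ethan-1-one F3. Its unhindered methyl enolate would then undergo a Claisen condensation with commercial methyl 2,4,5-trimethoxybenzoate (NaH, THF, reflux), in which an ester electrophile gives only the C-acylated product. The fallback comes back to the route at 6.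

**Further compounds**

F1 | step 4 | 1-(2,6-dihydroxy-3,4,5-trimethoxyphenyl)-3-(2,4,5-trimethoxyphenyl)propane-1,3-dione | COc1cc(OC)c(C(=O)CC(=O)c2c(O)c(OC)c(OC)c(OC)c2O)cc1OC
F2 | step 5 | 5,6,7,8-tetramethoxy-2-(2,4,5-trimethoxyphenyl)-4H-chromen-4-one | COc1cc(OC)c(-c2cc(=O)c3c(OC)c(OC)c(OC)c(OC)c3o2)cc1OC
F3 | step 3 | 1-(2,6-dibromo-3,4,5-trimethoxyphenyl)ethan-1-one | CC(=O)c1c(Br)c(OC)c(OC)c(OC)c1Br
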